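The route hinges on the C2–C3 bond of the cyclopentane ring (daucane numbering). Its carbons are the only adjacent pair of bare CH2 groups in the bicycle and hang between the all-carbon quaternary C1 and the tertiary alcohol C4, so the bond can be made as an alkene and saturated afterwards at no cost. Ring-closing metathesis of vinyl groups on C1 and C4 of a finished cycloheptane closes the five-membered ring and gives the trans-fused hydroazulene in one operation, with C1, C4, C5 and C6 already fixed. Precursor 25 is a cycloheptane with methyl and vinyl on C1, an (isopropyl)(vinyl)carbinol arm on C5, a C6 silyl ether and a C10 dioxolane.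

Key step: step 17

Numbering: daucane locants are used for every intermediate. C1 is the quaternary carbon bearing methyl C15, C2–C3 the bridge, C4 the carbinol, C5 the ring-fusion CH, C6 to C10 the other cycloheptane carbons, and C14 the exocyclic methylene. β is the face of C15 and α the face of H5. TBS = tert-butyldimethylsilyl.

Assumption: the lipase of step 2 acylates the R-configured carbinol carbon of meso-diol 3, the sense lipases show with the five-membered analogue.

Step 1
Reactants: 1 cyclohepta-1,3-diene
Product: 3 cis-cyclohept-2-ene-1,4-diol (meso), via endoperoxide 2 (not isolated)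
Conditions: O2, rose bengal, hν, MeOH, 0 °C; then thiourea, rt
Reagents that add atoms: dioxygen O=O
Why: Singlet-oxygen [4+2] cycloaddition to the s-cis diene followed by reductive O–O cleavage puts both hydroxyls on one face, so only the cis (meso) diol can form.

Step 2
Reactants: 3 cis-cyclohept-2-ene-1,4-diol
Product: 4 (1R,4S)-4-hydroxycyclohept-2-en-1-yl acetate
Conditions: immobilised Candida antarctica lipase B, vinyl acetate, t-BuOMe, rt
Reagents that add atoms: vinyl acetate C=COC(C)=O
Why: Enzymatic desymmetrisation by irreversible transesterification should acylate only the R carbinol carbon (future C10), leaving the S carbinol (future C6) free and fixing the absolute configuration of the whole route.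

Step 3
Reactants: 4 (1R,4S)-4-hydroxycyclohept-2-en-1-yl acetate
Product: 5 (1R,4S)-4-(tert-butyldimethylsilyloxy)cyclohept-2-en-1-yl acetate
Conditions: TBSCl, imidazole, DMF, rt
Reagents that add atoms: tert-butyldimethylsilyl chloride CC(C)(C)[Si](C)(C)Cl
Why: Imidazole-promoted silylation of the free secondary alcohol gives a bulky, base-stable ether that later directs the conjugate addition.

Step 4
Reactants: 5 (1R,4S)-4-(tert-butyldimethylsilyloxy)cyclohept-2-en-1-yl acetate
Product: 6 (1R,4S)-4-(tert-butyldimethylsilyloxy)cyclohept-2-en-1-ol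
Conditions: K2CO3 (0.2 equiv), MeOH, 0 °C to rt
Reagents that add atoms: none
Why: Base-catalysed transesterification with methanol removes the acetate and leaves the silyl ether intact.

Step 5
Reactants: 6 (1R,4S)-4-(tert-butyldimethylsilyloxy)cyclohept-2-en-1-ol
Product: 7 (S)-4-(tert-butyldimethylsilyloxy)cyclohept-2-en-1-one
Conditions: Dess–Martin periodinane, CH2Cl2, rt
Reagents that add atoms: none
Why: Dess–Martin oxidation of the allylic alcohol gives the enone under neutral conditions that leave the γ-silyloxy stereocentre (C6) untouched.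

Step 6
Reactants: 7 (S)-4-(tert-butyldimethylsilyloxy)cyclohept-2-en-1-one
Product: 8 (S)-4-(tert-butyldimethylsilyloxy)-2-iodocyclohept-2-en-1-one
Conditions: I2, pyridine–CH2Cl2, 0 °C to rt
Reagents that add atoms: iodine II
Why: α-Iodination of an enone by pyridine conjugate addition, enolate iodination and elimination (Baylis–Hillman-type activation) puts a coupling handle on the future C1 only.

Step 7
Reactants: 8 (S)-4-(tert-butyldimethylsilyloxy)-2-iodocyclohept-2-en-1-one; 9 dimethylzinc
Product: 10 (S)-4-(tert-butyldimethylsilyloxy)-2-methylcyclohept-2-en-1-one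
Conditions: Me2Zn, Pd(dppf)Cl2 (5 mol %), THF, 0 °C to rt
Reagents that add atoms: dimethylzinc C[Zn]C
Why: Negishi coupling of the α-iodoenone brings in methyl C15 under non-basic conditions, and it must come before C5 and C2 are attached because the group that enters C1 last ends trans to the C5 arm.

Step 8
Reactants: 10 (S)-4-(tert-butyldimethylsilyloxy)-2-methylcyclohept-2-en-1-one; 11 2-methylprop-1-enylmagnesium bromide
Product: 12 C1=C10 trimethylsilyl enol ether with 5β-(2-methylprop-1-enyl) and 6α-OTBS (5,6-trans)
Conditions: 11, CuBr·SMe2 (20 mol %), Me3SiCl, HMPA, THF, −78 to −40 °C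
Reagents that add atoms: 2-methylprop-1-enylmagnesium bromide CC(C)=C[Mg]Br; chlorotrimethylsilane C[Si](C)(C)Cl
Why: Copper-catalysed conjugate addition with silyl trapping delivers the alkenyl group to C5 anti to the bulky 6α-silyloxy group (5β) and stores the regiodefined C1=C10 enolate, a trisubstituted alkenyl group being chosen so that it can later be cleaved beside a vinyl group.

Step 9
Reactants: 12 C1=C10 trimethylsilyl enol ether; 13 formaldehyde
Product: 14 cycloheptanone (C10=O) with 1β-methyl, 1α-hydroxymethyl, 5β-(2-methylprop-1-enyl) and 6α-OTBS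
Conditions: aq. HCHO (37 %), Yb(OTf)3 (10 mol %), THF, rt
Reagents that add atoms: formaldehyde C=O
Why: In this aqueous Mukaiyama aldol (hydroxymethylation) the smallest carbon electrophile attacks the tetrasubstituted enol ether anti to the 5β-alkenyl group, which allylic strain against the C1 methyl holds pseudoaxial, so CH2OH (C2) enters α, the methyl ends β and quaternary C1 is set.

Step 10
Reactants: 14 hydroxymethyl ketone
Product: 15 keto aldehyde with 1β-methyl, 1α-formyl, 5β-(2-methylprop-1-enyl), 6α-OTBS and C10=O
Conditions: Dess–Martin periodinane, pyridine, CH2Cl2, 0 °C to rt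
Reagents that add atoms: none
Why: Buffered Dess–Martin oxidation converts the neopentyl primary alcohol into the aldehyde without the basic conditions that would invite retro-aldol loss of formaldehyde.

Step 11
Reactants: 15 keto aldehyde; 16 methyltriphenylphosphonium bromide
Product: 17 cycloheptanone (C10=O) with 1β-methyl, 1α-vinyl, 5β-(2-methylprop-1-enyl) and 6α-OTBS
Conditions: 16, KN(SiMe3)2, THF, 0 °C; then 15 (1.05 equiv ylide), −78 to 0 °C
Reagents that add atoms: methyltriphenylphosphonium bromide C[P+](c1ccccc1)(c1ccccc1)c1ccccc1.[Br-]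
Why: Wittig methylenation with about one equivalent of ylide is chemoselective for the aldehyde over the ketone flanked by the quaternary carbon and turns the formyl group into the C1 vinyl group.

Step 12
Reactants: 17 α-methyl-α-vinyl ketone
Product: 18 C10 ethylene ketal of 17
Conditions: (Me3SiOCH2)2, Me3SiOTf (10 mol %), CH2Cl2, −78 to −20 °C
Reagents that add atoms: 1,2-bis(trimethylsilyloxy)ethane C[Si](C)(C)OCCO[Si](C)(C)C
Why: Noyori ketalisation works at low temperature on ketones next to quaternary carbons and spares silyl ether and alkenes, and masking C10 as an achiral dioxolane avoids a reduction–reoxidation detour and a needless stereocentre.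

Step 13
Reactants: 18 C10 ethylene ketal
Product: 20 5β-carbaldehyde (C4) with 1β-methyl and 1α-vinyl and 6α-OTBS and C10 ketal, via secondary ozonide 19 (not isolated)
Conditions: O3 (1 equiv, Sudan Red 7B end point), CH2Cl2, −78 °C; then Me2S, −78 °C to rt
Reagents that add atoms: ozone [O-][O+]=O
Why: In this chemoselective ozonolysis the electron-rich trisubstituted alkene reacts much faster with electrophilic ozone than the monosubstituted vinyl group on quaternary C1, so only the C5 arm is cut back to the aldehyde after reductive work-up.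

Step 14
Reactants: 20 5β-carbaldehyde; 21 vinylmagnesium bromide
Product: 22 allylic alcohol, 5β-(1-hydroxyprop-2-enyl), both C4 epimers, otherwise as 20
Conditions: 21, THF, −78 °C; then H2O
Reagents that add atoms: vinylmagnesium bromide C=C[Mg]Br
Why: Grignard 1,2-addition to the aldehyde at low temperature outruns enolisation, and the new carbinol centre needs no control because step 15 erases it.

Step 15
Reactants: 22 allylic alcohol
Product: 23 vinyl ketone, 5β-acryloyl (C4=O), otherwise as 20
Conditions: Dess–Martin periodinane, pyridine, CH2Cl2, 0 °C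
Reagents that add atoms: none
Why: Buffered Dess–Martin oxidation gives the vinyl ketone without β-elimination of the C6 silyloxy group or epimerisation at C5.

Step 16
Reactants: 23 vinyl ketone; 24 isopropylmagnesium chloride
Product: 25 (1S,4S,5S,6S) metathesis precursor: C10 ethylene ketal cycloheptane with 1β-methyl, 1α-vinyl, 5β-[(S)-3-hydroxy-4-methylpent-1-en-3-yl] and 6α-OTBS
Conditions: LaCl3·2LiCl (1 equiv), THF, rt; then 24, −40 to 0 °C; then H2O
Reagents that add atoms: isopropylmagnesium chloride CC(C)[Mg]Cl
Why: In this lanthanide-promoted 1,2-Grignard addition the salt raises carbonyl electrophilicity and lowers basicity, which suppresses conjugate addition, β-hydride reduction and enolisation, and under Felkin–Anh control (quaternary C1 perpendicular to the carbonyl, vinyl next to H5) isopropyl enters from the C6 side to give the 4S carbinol (future 4β-OH), which is why vinyl goes on C4 first and isopropyl last, the reverse order being expected to give the C4 epimer.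

Step 17
Reactants: 25 metathesis precursor
Product: 26 (1S,4S,5S,6S) trans-fused cyclopentene: 4β-hydroxy-6α-(TBSO)-14-nordauc-2-en-10-one ethylene ketal (5αH, 1β-methyl)
Conditions: RuCl2(=CHPh)(PCy3)(H2IMes) (second-generation Grubbs catalyst, 5 mol %), toluene (2 mM), 80 °C, Ar sparge
Reagents that add atoms: none
Why: The ruthenium benzylidene exchanges with one terminal vinyl group to give a new alkylidene, this adds [2+2] to the second vinyl group, and cycloreversion of the metallacyclobutane expels ethylene and leaves C2=C3, which is ring-closing olefin metathesis of a 1,6-diene, the standard entry to cyclopentenes and well known for allylic quaternary and tertiary-carbinol carbons. The one ring formed is the five-membered carbocycle C1–C2–C3–C4–C5, closed by joining the inner vinyl carbons of two arms that sit trans and gauche on the adjacent ring atoms C1 and C5. No stereocentre is created: C6, C5, C1 and C4 come from steps 2, 8, 9 and 16, none can epimerise under neutral conditions, and the trans ring fusion is simply carried over. The selectivity needed is intramolecular closure over cross-metathesis, secured by high dilution, removal of ethylene, the absence of any third alkene in 25 and the full substitution at C1 and C4 (gem-disubstituent effect). The free allylic hydroxyl is tolerated by the catalyst and is known to speed metathesis of the neighbouring vinyl group, which offsets the crowding by isopropyl.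

Step 18
Reactants: 26 trans-fused cyclopentene
Product: 27 4β-hydroxy-6α-(TBSO)-14-nordaucan-10-one ethylene ketal
Conditions: H2 (1 atm), Pd/C (10 wt %), EtOAc, rt
Reagents that add atoms: none
Why: Heterogeneous catalytic hydrogenation saturates the only alkene, forms no stereocentre and leaves tertiary alcohol, silyl ether and ketal untouched.

Step 19
Reactants: 27 saturated ketal
Product: 28 4β-hydroxy-6α-(TBSO)-14-nordaucan-10-one
Conditions: PPTS, acetone–H2O, 55 °C
Reagents that add atoms: water O
Why: Acid-catalysed acetal hydrolysis releases the crowded dioxolane under conditions too mild to cleave the hindered secondary silyl ether or dehydrate the C4 alcohol.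

Step 20
Reactants: 28 C10 ketone
Product: 30 4β-hydroxy-6α-(TBSO)-14-nordauc-9-en-10-yl trifluoromethanesulfonate, via dipotassium enolate 29 (not isolated)
Conditions: KN(SiMe3)2 (2.2 equiv), THF, −78 °C; then PhNTf2, −78 to 0 °C; then H2O
Reagents that add atoms: N-phenylbis(trifluoromethanesulfonimide) O=S(=O)(N(c1ccccc1)S(=O)(=O)C(F)(F)F)C(F)(F)F
Why: In this enolate O-triflation deprotonation can only occur at C9 because C1 is quaternary, and the mild triflyl donor reacts at the enolate oxygen rather than at the hindered tertiary alkoxide, which is reprotonated on work-up.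

Step 21
Reactants: 30 enol triflate
Product: 31 6α-(TBSO)-14-nordauc-9-en-4β-ol
Conditions: Pd(OAc)2 (5 mol %), PPh3, HCO2H, Et3N, DMF, 60 °C
Reagents that add atoms: none
Why: Palladium-catalysed formate reduction of a vinyl triflate (oxidative addition, formate exchange, decarboxylation, reductive elimination) gives the C9=C10 alkene and is well known for enol triflates next to quaternary carbons.

Step 22
Reactants: 31 C9=C10 alkene
Product: 32 4β-hydroxy-6α-(TBSO)-14-nordauc-9-en-8-one
Conditions: Rh2(cap)4 (dirhodium tetracaprolactamate, 1 mol %), t-BuOOH, K2CO3, CH2Cl2, rt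
Reagents that add atoms: tert-butyl hydroperoxide CC(C)(C)OO
Why: In this dirhodium-catalysed allylic oxidation C8 is the only allylic carbon that bears hydrogen, and the allyl radical should be captured at unhindered C8 rather than at neopentyl C10, giving the C8 enone.

Step 23
Reactants: 32 C8 enone
Product: 33 4β,9α,10α-trihydroxy-6α-(TBSO)-14-nordaucan-8-one
Conditions: OsO4 (5 mol %), N-methylmorpholine N-oxide, citric acid, t-BuOH–H2O, rt
Reagents that add atoms: osmium tetroxide O=[Os](=O)(=O)=O; N-methylmorpholine N-oxide C[N+]1([O-])CCOCC1; water O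
Why: Catalytic osmium tetroxide syn-dihydroxylation with an N-oxide co-oxidant forms both C–O bonds on one face, and because the axial 1β-methyl shields the β face of C9=C10 in the trans-fused bicycle, attack from the α face sets 9α-OH and 10α-OH together.

Step 24
Reactants: 33 dihydroxy ketone
Product: 34 9α,10α-O-isopropylidene derivative of 33
Conditions: Me2C(OMe)2, PPTS (cat.), CH2Cl2, rt
Reagents that add atoms: 2,2-dimethoxypropane COC(C)(C)OC
Why: Acid-catalysed transketalisation engages only the cis-vicinal diol and protects the α,β-dihydroxy ketone against retro-aldol cleavage in the next step.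

Step 25
Reactants: 34 acetonide ketone; 16 methyltriphenylphosphonium bromide
Product: 35 6α-(TBSO)-9α,10α-(isopropylidenedioxy)dauc-8(14)-en-4β-ol
Conditions: 16 (4 equiv), KN(SiMe3)2, THF, 0 °C; then 34, 0 °C to rt
Reagents that add atoms: methyltriphenylphosphonium bromide C[P+](c1ccccc1)(c1ccccc1)c1ccccc1.[Br-]
Why: Wittig methylenation is reliable for ketones flanked by a fused acetonide oxygen, excess ylide covers the free C4 hydroxyl, and the cis-fused dioxolane keeps C9 from epimerising while C14 is installed.

Step 26
Reactants: 35 silyl ether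
Product: 36 9α,10α-(isopropylidenedioxy)dauc-8(14)-ene-4β,6α-diol
Conditions: n-Bu4NF, THF, rt to 45 °C
Reagents that add atoms: none
Why: Fluoride-induced desilylation, driven by the strong Si–F bond, frees the C6 hydroxyl while acetonide and alkene stay untouched.

Step 27
Reactants: 36 diol; 37 isovaleric anhydride
Product: 38 6α-isovaleroyloxy-9α,10α-(isopropylidenedioxy)dauc-8(14)-en-4β-ol
Conditions: 37, DMAP, Et3N, CH2Cl2, rt
Reagents that add atoms: isovaleric anhydride CC(C)CC(=O)OC(=O)CC(C)C
Why: DMAP-catalysed acylation discriminates cleanly between the secondary C6 hydroxyl and the hindered tertiary C4 hydroxyl, the only two free OH groups.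

Step 28
Reactants: 38 ester acetonide
Product: 39 target, 6α-isovaleroyloxydauc-8(14)-ene-4β,9α,10α-triol, (1S,4R,5S,6S,9R,10S)
Conditions: AcOH–H2O (4:1), 40 °C
Reagents that add atoms: none
Why: Mild aqueous acid hydrolysis of the acetonide releases the 9α,10α-diol without touching the ester, the allylic system or the tertiary alcohol.

Compound list
1 | cyclohepta-1,3-diene | C1=CC=CCCC1 | starting material
2 | 6,7-dioxabicyclo[3.2.2]non-8-ene (endoperoxide) | C1CC[C@H](OO2)C=C[C@@H]12 | intermediate
3 | cis-cyclohept-2-ene-1,4-diol (meso, 1R,4S) | C1CC[C@H](O)C=C[C@@H]1O | intermediate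
4 | (1R,4S)-4-hydroxycyclohept-2-en-1-yl acetate | C1CC[C@H](O)C=C[C@@H]1OC(C)=O | intermediate
5 | (1R,4S)-4-(tert-butyldimethylsilyloxy)cyclohept-2-en-1-yl acetate | C1CC[C@H](O[Si](C)(C)C(C)(C)C)C=C[C@@H]1OC(C)=O | intermediate
6 | (1R,4S)-4-(tert-butyldimethylsilyloxy)cyclohept-2-en-1-ol | C1CC[C@H](O[Si](C)(C)C(C)(C)C)C=C[C@@H]1O | intermediate
7 | (S)-4-(tert-butyldimethylsilyloxy)cyclohept-2-en-1-one | C1CC[C@H](O[Si](C)(C)C(C)(C)C)C=CC1=O | intermediate
8 | (S)-4-(tert-butyldimethylsilyloxy)-2-iodocyclohept-2-en-1-one | C1CC[C@H](O[Si](C)(C)C(C)(C)C)C=C(I)C1=O | intermediate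
9 | dimethylzinc | C[Zn]C | starting material
10 | (S)-4-(tert-butyldimethylsilyloxy)-2-methylcyclohept-2-en-1-one | C1CC[C@H](O[Si](C)(C)C(C)(C)C)C=C(C)C1=O | intermediate
11 | 2-methylprop-1-enylmagnesium bromide | CC(C)=C[Mg]Br | starting material
12 | C1=C10 trimethylsilyl enol ether, 5β-(2-methylprop-1-enyl), 6α-OTBS | C1CC[C@H](O[Si](C)(C)C(C)(C)C)[C@@H](C=C(C)C)C(C)=C1O[Si](C)(C)C | intermediate
13 | formaldehyde | C=O | starting material
14 | C10 ketone, 1β-methyl, 1α-hydroxymethyl, 5β-(2-methylprop-1-enyl), 6α-OTBS | C1CC[C@H](O[Si](C)(C)C(C)(C)C)[C@@H](C=C(C)C)[C@](C)(CO)C1=O | intermediate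
15 | C10 ketone, 1β-methyl, 1α-formyl, 5β-(2-methylprop-1-enyl), 6α-OTBS | C1CC[C@H](O[Si](C)(C)C(C)(C)C)[C@@H](C=C(C)C)[C@](C)(C=O)C1=O | intermediate
16 | methyltriphenylphosphonium bromide | C[P+](c1ccccc1)(c1ccccc1)c1ccccc1.[Br-] | starting material
17 | C10 ketone, 1β-methyl, 1α-vinyl, 5β-(2-methylprop-1-enyl), 6α-OTBS | C1CC[C@H](O[Si](C)(C)C(C)(C)C)[C@@H](C=C(C)C)[C@](C)(C=C)C1=O | intermediate
18 | C10 ethylene ketal of 17 | C1CC[C@H](O[Si](C)(C)C(C)(C)C)[C@@H](C=C(C)C)[C@](C)(C=C)C12OCCO2 | intermediate
19 | secondary ozonide (3,3-dimethyl-1,2,4-trioxolan-5-yl on C5) | C1CC[C@H](O[Si](C)(C)C(C)(C)C)[C@@H](C3OOC(C)(C)O3)[C@](C)(C=C)C12OCCO2 | intermediate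
20 | 5β-carbaldehyde, 1β-methyl, 1α-vinyl, 6α-OTBS, C10 ketal | C1CC[C@H](O[Si](C)(C)C(C)(C)C)[C@@H](C=O)[C@](C)(C=C)C12OCCO2 | intermediate
21 | vinylmagnesium bromide | C=C[Mg]Br | starting material
22 | 5β-(1-hydroxyprop-2-enyl) compound, C4 epimers | C1CC[C@H](O[Si](C)(C)C(C)(C)C)[C@@H](C(O)C=C)[C@](C)(C=C)C12OCCO2 | intermediate
23 | 5β-acryloyl compound (vinyl ketone) | C1CC[C@H](O[Si](C)(C)C(C)(C)C)[C@@H](C(=O)C=C)[C@](C)(C=C)C12OCCO2 | intermediate
24 | isopropylmagnesium chloride | CC(C)[Mg]Cl | starting material
25 | metathesis precursor (1S,4S,5S,6S) | C1CC[C@H](O[Si](C)(C)C(C)(C)C)[C@@H]([C@@](O)(C=C)C(C)C)[C@](C)(C=C)C12OCCO2 | intermediate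
26 | 4β-hydroxy-6α-(TBSO)-14-nordauc-2-en-10-one ethylene ketal | C1CC[C@H](O[Si](C)(C)C(C)(C)C)[C@@H]2[C@](C)(C=C[C@@]2(O)C(C)C)C13OCCO3 | intermediate
27 | 4β-hydroxy-6α-(TBSO)-14-nordaucan-10-one ethylene ketal | C1CC[C@H](O[Si](C)(C)C(C)(C)C)[C@@H]2[C@](C)(CC[C@@]2(O)C(C)C)C13OCCO3 | intermediate
28 | 4β-hydroxy-6α-(TBSO)-14-nordaucan-10-one | C1CC[C@H](O[Si](C)(C)C(C)(C)C)[C@@H]2[C@](C)(CC[C@@]2(O)C(C)C)C1=O | intermediate
29 | dipotassium C9=C10 enolate C4 alkoxide of 28 | [K+].[K+].C1C[C@H](O[Si](C)(C)C(C)(C)C)[C@@H]2[C@](C)(CC[C@@]2([O-])C(C)C)C([O-])=C1 | intermediate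
30 | 4β-hydroxy-6α-(TBSO)-14-nordauc-9-en-10-yl triflate | C1C[C@H](O[Si](C)(C)C(C)(C)C)[C@@H]2[C@](C)(CC[C@@]2(O)C(C)C)C(OS(=O)(=O)C(F)(F)F)=C1 | intermediate
31 | 6α-(TBSO)-14-nordauc-9-en-4β-ol | C1C[C@H](O[Si](C)(C)C(C)(C)C)[C@@H]2[C@](C)(CC[C@@]2(O)C(C)C)C=C1 | intermediate
32 | 4β-hydroxy-6α-(TBSO)-14-nordauc-9-en-8-one | O=C1C[C@H](O[Si](C)(C)C(C)(C)C)[C@@H]2[C@](C)(CC[C@@]2(O)C(C)C)C=C1 | intermediate
33 | 4β,9α,10α-trihydroxy-6α-(TBSO)-14-nordaucan-8-one | O=C1C[C@H](O[Si](C)(C)C(C)(C)C)[C@@H]2[C@](C)(CC[C@@]2(O)C(C)C)[C@H](O)[C@@H]1O | intermediate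
34 | 9α,10α-acetonide of 33 | O=C1C[C@H](O[Si](C)(C)C(C)(C)C)[C@@H]2[C@](C)(CC[C@@]2(O)C(C)C)[C@H](OC(C)(C)O3)[C@@H]13 | intermediate
35 | 6α-(TBSO)-9α,10α-(isopropylidenedioxy)dauc-8(14)-en-4β-ol | C=C1C[C@H](O[Si](C)(C)C(C)(C)C)[C@@H]2[C@](C)(CC[C@@]2(O)C(C)C)[C@H](OC(C)(C)O3)[C@@H]13 | intermediate
36 | 9α,10α-(isopropylidenedioxy)dauc-8(14)-ene-4β,6α-diol | C=C1C[C@H](O)[C@@H]2[C@](C)(CC[C@@]2(O)C(C)C)[C@H](OC(C)(C)O3)[C@@H]13 | intermediate
37 | isovaleric anhydride | CC(C)CC(=O)OC(=O)CC(C)C | starting material
38 | 6α-isovaleroyloxy-9α,10α-(isopropylidenedioxy)dauc-8(14)-en-4β-ol | C=C1C[C@H](OC(=O)CC(C)C)[C@@H]2[C@](C)(CC[C@@]2(O)C(C)C)[C@H](OC(C)(C)O3)[C@@H]13 | intermediate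
39 | 6α-isovaleroyloxydauc-8(14)-ene-4β,9α,10α-triol (CNP0204264.1) | C=C1C[C@H](OC(=O)CC(C)C)[C@@H]2[C@](C)(CC[C@@]2(O)C(C)C)[C@H](O)[C@@H]1O | target

Total step count: 28. Longest linear sequence: 28 steps (1 to 39). The partners 9, 11, 13, 16, 21, 24 and 37 are purchased.

Steps most likely to fail

Step 17 (ring-closing metathesis).
- **What may go wrong:** initiation may be sluggish because both vinyl groups sit on fully substituted carbons. The catalyst may decay before closure, intermolecular metathesis may take over, or the double bonds may migrate.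
- **Fallback:** it sets out from aldehyde 20 and returns at 27, closing the ring at C3–C4 instead. Isopropylmagnesium chloride 24 is added to 20 to give the secondary carbinol F1. Dess–Martin oxidation gives the isopropyl ketone F2. Hydroboration of the C1 vinyl group with 9-BBN and NaBO3 work-up gives the primary alcohol F3, and Appel iodination (I2, PPh3, imidazole) gives the primary iodide F4. SmI2 with HMPA in THF then closes the five-membered ring in an intramolecular samarium Barbier reaction.
- **Stereochemistry of the fallback:** the two-carbon tether forces attack from the C1 side of the carbonyl with isopropyl turned towards H5. This gives the 4β-hydroxyl of 27 directly and makes the hydrogenation unnecessary.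

Step 16 (isopropyl addition to the vinyl ketone).
- **What may go wrong:** conjugate addition, β-hydride transfer from the Grignard reagent, enolisation followed by loss of the C6 silyloxy group, or eroded facial selectivity.
- **Fallback:** it sets out from 23 and returns at 27, carrying the isopropyl group in masked form. Isopropenylmagnesium bromide with CeCl3, an sp2 nucleophile without β-hydrogens, adds 1,2 from the same Felkin–Anh face to give the isopropenyl vinyl carbinol F5. The same ruthenium catalyst joins the two monosubstituted vinyl groups faster than it engages the 1,1-disubstituted isopropenyl group and gives the isopropenyl cyclopentene F6. Hydrogenation over Pd/C saturates C2=C3 and the isopropenyl group together to give 27.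

Step 22 (allylic oxidation at C8).
- **What may go wrong:** slow hydrogen abstraction, oxygen capture at the wrong end of the allyl system, or over-oxidation.
- **Fallback:** it sets out from ketone 28 and returns at 32, replacing steps 20 to 22 by a regiodefined 1,3-carbonyl transposition. IBX in DMSO at 70 °C dehydrogenates 28 to the C8=C9 enone F7. Weitz–Scheffer epoxidation (H2O2, NaOH, MeOH) from the open α face gives the epoxy ketone F8. Wharton transposition (N2H4·H2O, AcOH, MeOH) gives the C9=C10 allylic alcohol F9, and MnO2 oxidises it to 32.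

Further compounds
F1 | step 17 | 5β-(1-hydroxy-2-methylpropyl) compound, C4 epimers, 1β-methyl, 1α-vinyl, 6α-OTBS, C10 ketal | C1CC[C@H](O[Si](C)(C)C(C)(C)C)[C@@H](C(O)C(C)C)[C@](C)(C=C)C12OCCO2
F2 | step 17 | 5β-isobutyryl compound (isopropyl ketone) | C1CC[C@H](O[Si](C)(C)C(C)(C)C)[C@@H](C(=O)C(C)C)[C@](C)(C=C)C12OCCO2
F3 | step 17 | 1α-(2-hydroxyethyl) isopropyl ketone | C1CC[C@H](O[Si](C)(C)C(C)(C)C)[C@@H](C(=O)C(C)C)[C@](C)(CCO)C12OCCO2
F4 | step 17 | 1α-(2-iodoethyl) isopropyl ketone | C1CC[C@H](O[Si](C)(C)C(C)(C)C)[C@@H](C(=O)C(C)C)[C@](C)(CCI)C12OCCO2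
F5 | step 16 | isopropenyl vinyl carbinol, analogue of 25 with isopropenyl on C4 | C1CC[C@H](O[Si](C)(C)C(C)(C)C)[C@@H]([C@@](O)(C=C)C(C)=C)[C@](C)(C=C)C12OCCO2
F6 | step 16 | isopropenyl cyclopentene, analogue of 26 with isopropenyl on C4 | C1CC[C@H](O[Si](C)(C)C(C)(C)C)[C@@H]2[C@](C)(C=C[C@@]2(O)C(C)=C)C13OCCO3
F7 | step 22 | 4β-hydroxy-6α-(TBSO)-14-nordauc-8-en-10-one | C1[C@H](O[Si](C)(C)C(C)(C)C)[C@@H]2[C@](C)(CC[C@@]2(O)C(C)C)C(=O)C=C1
F8 | step 22 | 8α,9α-epoxy-4β-hydroxy-6α-(TBSO)-14-nordaucan-10-one | C1[C@H](O[Si](C)(C)C(C)(C)C)[C@@H]2[C@](C)(CC[C@@]2(O)C(C)C)C(=O)[C@@H]3O[C@H]13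
F9 | step 22 | 6α-(TBSO)-14-nordauc-9-ene-4β,8α-diol | O[C@@H]1C[C@H](O[Si](C)(C)C(C)(C)C)[C@@H]2[C@](C)(CC[C@@]2(O)C(C)C)C=C1
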